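**Plan**
1. Prostanoid numbering is used: C1 is the ester carbon, the ring is C8–C12, and C20 is the chain end. The retrosynthetic cuts, in order, are: O–Si at C12 and O–acetyl at C7; C7–C8 (aldol, releases the C1–C7 Z-enal); C9–C10 and C11–C12 together (releases a C2 acetylide and an acyclic C9/C8/C12–C20 acid chloride); C13–C14 (epoxide opening).
2. Enabling feature: in the cyclopentenone ring the C10(Br)=C11H unit lies between acyl carbon C9 and carbinol carbon C12, and C12 stands 1,5 to C11 along C11–C10–C9–C8–C12. The ring is therefore the C–H insertion product of a bromo(acyl)vinylidene, which is a rearranged bromoynone, and the bromine on C10 is the trace of the 1,2-shift that makes the carbene.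
3. Forward order: the C12–C20 chain is built first (epoxide plus heptyne, then Lindlar). The only ring closes in step 8, when the C2 unit is inserted between C9 and the C12–H bond. The C1–C7 chain is then joined by aldol addition, followed by acetylation and desilylation.
4. Stereochemistry: C12 comes from ethyl (R)-4-chloro-3-hydroxybutanoate and is carried from the secondary carbinol to the fully substituted carbon by retentive C–H insertion. C8 and C7 follow from C12 by a substrate-controlled anti aldol. Both Z alkenes come from Lindlar semi-hydrogenation.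

Key step: step 8

Remark: the SMILES reads as (7S,8R,12S). This places the C8 side chain cis to the C12 hydroxyl, trans to the octenyl chain, and C7/C8 anti.

Step 1
Reactants: 1 ethyl (R)-4-chloro-3-hydroxybutanoate
Product: 2 ethyl (R)-2-(oxiran-2-yl)acetate
Conditions: Ag2O, DME, 60 °C, dark
Reagents that add atoms: none
Why: Silver-assisted intramolecular Williamson etherification of the chlorohydrin closes the epoxide without breaking the C–O bond of the stereocentre and avoids the base-induced opening to the 4-hydroxycrotonate.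

Step 2
Reactants: 2 ethyl (R)-2-(oxiran-2-yl)acetate, 3 hept-1-yne
Product: 6 ethyl (S)-3-hydroxyundec-5-ynoate, via hept-1-ynyllithium 4 (not isolated), via lithium alkoxytrifluoroborate 5 (not isolated)
Conditions: 3, n-BuLi, THF, −78 °C; BF3·OEt2; then 2, −78 °C; aqueous work-up
Reagents that add atoms: none
Why: Yamaguchi–Hirao alkynylation opens the BF3-activated epoxide by SN2 attack at its CH2 terminus (C13–C14 bond) while the ester is left alone at −78 °C, and the stereocentre is not touched (the descriptor changes only through the priorities).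

Step 3
Reactants: 6 ethyl (S)-3-hydroxyundec-5-ynoate
Product: 7 ethyl (S,Z)-3-hydroxyundec-5-enoate
Conditions: H2 (1 atm), Pd/CaCO3–Pb(OAc)2, quinoline, EtOAc, rt
Reagents that add atoms: none
Why: Lindlar semi-hydrogenation adds hydrogen syn to the alkyne and should give the C14=C15 Z alkene.

Step 4
Reactants: 7 ethyl (S,Z)-3-hydroxyundec-5-enoate
Product: 9 (S,Z)-3-hydroxyundec-5-enoic acid, via lithium carboxylate 8 (not isolated)
Conditions: LiOH, THF/H2O, rt; then aq. HCl to pH 3
Reagents that add atoms: lithium hydroxide [Li+].[OH-]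
Why: Ester saponification at room temperature proceeds by acyl–oxygen cleavage and leaves the carbinol centre and the skipped alkene untouched.

Step 5
Reactants: 9 (S,Z)-3-hydroxyundec-5-enoic acid
Product: 10 tert-butyldimethylsilyl (S,Z)-3-(tert-butyldimethylsilyloxy)undec-5-enoate
Conditions: TBSCl (2.5 equiv), imidazole, DMF, rt
Reagents that add atoms: tert-butyldimethylsilyl chloride CC(C)(C)[Si](C)(C)Cl
Why: Imidazole-promoted silylation covers both the alcohol and the acid, giving the ether that later activates C12–H and a silyl ester suited to neutral activation.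

Step 6
Reactants: 10 tert-butyldimethylsilyl (S,Z)-3-(tert-butyldimethylsilyloxy)undec-5-enoate
Product: 11 (S,Z)-3-(tert-butyldimethylsilyloxy)undec-5-enoyl chloride
Conditions: (COCl)2, DMF (cat.), CH2Cl2, 0 °C → rt; volatiles removed in vacuo
Reagents that add atoms: oxalyl chloride O=C(Cl)C(=O)Cl
Why: Vilsmeier-type conversion of a silyl ester to the acid chloride releases no HCl, so the secondary silyl ether and the β-oxygenated chain should survive.

Step 7
Reactants: 12 ethynyltrimethylsilane
Product: 13 silver (trimethylsilyl)acetylide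
Conditions: AgNO3, Et3N, MeCN, rt, dark; the precipitate is filtered off and dried
Reagents that add atoms: silver nitrate [Ag+].[O-][N+](=O)[O-]
Why: Argentation of the terminal alkyne C–H with amine base precipitates the polymeric silver acetylide, a mild, non-basic and halide-free alkynyl donor.

Step 8
Reactants: 11 (S,Z)-3-(tert-butyldimethylsilyloxy)undec-5-enoyl chloride, 13 silver (trimethylsilyl)acetylide
Product: 16 (S)-2-bromo-4-(tert-butyldimethylsilyloxy)-4-[(Z)-oct-2-en-1-yl]cyclopent-2-en-1-one, via silyl ynone 14 (not isolated), via bromoynone 15 (not isolated)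
Conditions: ClCH2CH2Cl, 4 Å MS, 40 °C; then NBS (1.0 equiv), AgNTf2 (5 mol %), rt, dark; then (BrettPhos)AuNTf2 (5 mol %), 60 °C (one flask)
Reagents that add atoms: N-bromosuccinimide O=C1CCC(=O)N1Br
Why: Proposed new method: three known reaction types are merged in one flask so that a C2 unit is inserted between acyl carbon C9 and the C12–H bond: the polymeric silver acetylide 13 is C-acylated by 11 with precipitation of AgCl (C9–C10, without a free acylium ion that could attack C14=C15), silver-catalysed bromodesilylation with NBS gives bromoynone 15, and cationic monovalent gold then induces a 1,2-shift of bromine from C11 to C10 to give a gold-bound bromo(acyl)vinylidene whose carbene carbon C11 inserts into C12–H (C11–C12). The closest known reactions are the acylation of silver acetylides by acid chlorides, the NBS/silver bromodesilylation of silyl alkynes, the gold-catalysed cycloisomerisation of 1-bromoalkynyl ketones to 2-bromocyclopent-2-enones and the thermal α-alkynone cyclisation; only their union is new, and it should be feasible because the first stage leaves 14 and insoluble AgCl, so no halide ion reaches the gold catalyst. The five-membered ring closes by 1,5 C–H insertion of the vinylidene (C11 onto C12 across C10–C9–C8), a formal [3+2] annulation. The only new stereocentre, C12, is controlled by the carbinol centre of 11: the C–C bond forms on the face from which hydrogen departs, so the insertion (concerted, or hydride shift followed by immediate collapse of the tethered ion pair) should go with retention and turn the (S) secondary silyl ether into the (S) fully substituted carbon. The step needs site selectivity for C12–H, which is the only C–H 1,5 to C11 (C8 carries no other branch at this stage) and is activated by the silyloxy oxygen, whereas C13–H is 1,6 and C14=C15 lies further away. It also needs control of the halogen position, which the mechanism secures because the migrating bromine can only end on C10, next to the carbonyl group.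

Step 9
Reactants: 17 hex-5-ynoic acid
Product: 20 7-hydroxyhept-5-ynoic acid, via dilithio hexynoate 18 (not isolated), via dilithium alkoxide carboxylate 19 (not isolated)
Conditions: n-BuLi (2.1 equiv), THF, −78 → 0 °C; (CH2O)n, 0 °C → rt; then aq. HCl
Reagents that add atoms: paraformaldehyde (as formaldehyde) C=O
Why: Hydroxymethylation of an acetylide: in the carboxylate/acetylide dianion only the acetylide carbon is nucleophilic enough to add to formaldehyde.

Step 10
Reactants: 20 7-hydroxyhept-5-ynoic acid
Product: 21 methyl 7-hydroxyhept-5-ynoate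
Conditions: MeOH, H2SO4 (cat.), rt
Reagents that add atoms: methanol CO
Why: Fischer esterification in excess methanol converts the acid selectively, and the propargylic alcohol is inert under these conditions.

Step 11
Reactants: 21 methyl 7-hydroxyhept-5-ynoate
Product: 22 methyl (Z)-7-hydroxyhept-5-enoate
Conditions: H2 (1 atm), Pd/CaCO3–Pb(OAc)2, quinoline, EtOAc, rt
Reagents that add atoms: none
Why: Lindlar semi-hydrogenation (syn addition) should give the C5=C6 Z alkene.

Step 12
Reactants: 22 methyl (Z)-7-hydroxyhept-5-enoate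
Product: 23 methyl (Z)-7-oxohept-5-enoate
Conditions: TEMPO (10 mol %), PhI(OAc)2, CH2Cl2, 0 °C → rt; used at once
Reagents that add atoms: none
Why: Oxoammonium (TEMPO) oxidation of the allylic alcohol runs close to neutrality and stops at the aldehyde, so the Z geometry should be kept.

Step 13
Reactants: 16 (S)-2-bromo-4-(tert-butyldimethylsilyloxy)-4-[(Z)-oct-2-en-1-yl]cyclopent-2-en-1-one, 23 methyl (Z)-7-oxohept-5-enoate
Product: 26 methyl (5Z,7S)-7-[(1R,2S)-4-bromo-2-(tert-butyldimethylsilyloxy)-2-[(Z)-oct-2-en-1-yl]-5-oxocyclopent-3-en-1-yl]-7-hydroxyhept-5-enoate, via lithium dienolate 24 (not isolated), via lithium aldolate 25 (not isolated)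
Conditions: LDA, THF, −78 °C; then 23, −78 °C; AcOH quench at −78 °C
Reagents that add atoms: none
Why: Kinetic lithium aldol addition through a Zimmerman–Traxler chair: C8 is the only enolisable position, the ring-locked E-enolate 24 should give the 7,8-anti adduct, and the aldehyde should reach C8 on the face bearing the C12–O bond, anti to the octenyl CH2 (larger first atom, better σ-donor), which sets 8R and with it 7S.

Step 14
Reactants: 26 methyl (5Z,7S)-7-[(1R,2S)-4-bromo-2-(tert-butyldimethylsilyloxy)-2-[(Z)-oct-2-en-1-yl]-5-oxocyclopent-3-en-1-yl]-7-hydroxyhept-5-enoate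
Product: 27 methyl (5Z,7S)-7-acetoxy-7-[(1R,2S)-4-bromo-2-(tert-butyldimethylsilyloxy)-2-[(Z)-oct-2-en-1-yl]-5-oxocyclopent-3-en-1-yl]hept-5-enoate
Conditions: Ac2O, pyridine, CH2Cl2, 0 °C
Reagents that add atoms: acetic anhydride CC(=O)OC(C)=O
Why: O-Acylation of the secondary allylic alcohol with retention at C7, kept cold and free of stronger bases so that the β-acetoxy ketone does not eliminate.

Step 15
Reactants: 27 methyl (5Z,7S)-7-acetoxy-7-[(1R,2S)-4-bromo-2-(tert-butyldimethylsilyloxy)-2-[(Z)-oct-2-en-1-yl]-5-oxocyclopent-3-en-1-yl]hept-5-enoate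
Product: 28 methyl (5Z,7S)-7-acetoxy-7-[(1R,2S)-4-bromo-2-hydroxy-2-[(Z)-oct-2-en-1-yl]-5-oxocyclopent-3-en-1-yl]hept-5-enoate
Conditions: HF·pyridine, THF, 0 °C → rt
Reagents that add atoms: none
Why: Fluoride-driven cleavage of the tertiary silyl ether in a weakly acidic medium frees the C12 hydroxyl without base, so neither acetate elimination, C8 epimerisation nor retro-aldol ring opening should occur.

**Compound list**
1 | ethyl (R)-4-chloro-3-hydroxybutanoate | ClC[C@@H](CC(=O)OCC)O | starting material
2 | ethyl (R)-2-(oxiran-2-yl)acetate | C1[C@@H](CC(=O)OCC)O1 | intermediate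
3 | hept-1-yne | C#CCCCCC | starting material
4 | hept-1-ynyllithium | [Li]C#CCCCCC | intermediate
5 | lithium trifluoroborate adduct of the alkoxide of 6 | [Li+].CCCCCC#CC[C@@H](CC(=O)OCC)O[B-](F)(F)F | intermediate
6 | ethyl (S)-3-hydroxyundec-5-ynoate | CCCCCC#CC[C@@H](CC(=O)OCC)O | intermediate
7 | ethyl (S,Z)-3-hydroxyundec-5-enoate | CCCCC/C=C\C[C@@H](CC(=O)OCC)O | intermediate
8 | lithium (S,Z)-3-hydroxyundec-5-enoate | [Li+].CCCCC/C=C\C[C@@H](CC(=O)[O-])O | intermediate
9 | (S,Z)-3-hydroxyundec-5-enoic acid | CCCCC/C=C\C[C@@H](CC(=O)O)O | intermediate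
10 | tert-butyldimethylsilyl (S,Z)-3-(tert-butyldimethylsilyloxy)undec-5-enoate | CCCCC/C=C\C[C@@H](CC(=O)O[Si](C)(C)C(C)(C)C)O[Si](C)(C)C(C)(C)C | intermediate
11 | (S,Z)-3-(tert-butyldimethylsilyloxy)undec-5-enoyl chloride | CCCCC/C=C\C[C@@H](CC(=O)Cl)O[Si](C)(C)C(C)(C)C | intermediate
12 | ethynyltrimethylsilane | C#C[Si](C)(C)C | starting material
13 | silver (trimethylsilyl)acetylide | [Ag]C#C[Si](C)(C)C | intermediate
14 | (S,Z)-5-(tert-butyldimethylsilyloxy)-1-(trimethylsilyl)tridec-7-en-1-yn-3-one | CCCCC/C=C\C[C@@H](CC(=O)C#C[Si](C)(C)C)O[Si](C)(C)C(C)(C)C | intermediate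
15 | (S,Z)-1-bromo-5-(tert-butyldimethylsilyloxy)tridec-7-en-1-yn-3-one | CCCCC/C=C\C[C@@H](CC(=O)C#CBr)O[Si](C)(C)C(C)(C)C | intermediate
16 | (S)-2-bromo-4-(tert-butyldimethylsilyloxy)-4-[(Z)-oct-2-en-1-yl]cyclopent-2-en-1-one | CCCCC/C=C\C[C@@]1(O[Si](C)(C)C(C)(C)C)C=C(Br)C(=O)C1 | intermediate
17 | hex-5-ynoic acid | C#CCCCC(=O)O | starting material
18 | lithium 6-lithiohex-5-ynoate | [Li]C#CCCCC(=O)O[Li] | intermediate
19 | dilithium 7-oxidohept-5-ynoate | [Li]OCC#CCCCC(=O)O[Li] | intermediate
20 | 7-hydroxyhept-5-ynoic acid | OCC#CCCCC(=O)O | intermediate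
21 | methyl 7-hydroxyhept-5-ynoate | OCC#CCCCC(=O)OC | intermediate
22 | methyl (Z)-7-hydroxyhept-5-enoate | OC/C=C\CCCC(=O)OC | intermediate
23 | methyl (Z)-7-oxohept-5-enoate | O=C/C=C\CCCC(=O)OC | intermediate
24 | lithium cross-conjugated dienolate of 16 | CCCCC/C=C\C[C@@]1(O[Si](C)(C)C(C)(C)C)C=C(Br)C(O[Li])=C1 | intermediate
25 | lithium aldolate of 26 | CCCCC/C=C\C[C@@]1(O[Si](C)(C)C(C)(C)C)C=C(Br)C(=O)[C@@H]1[C@H](/C=C\CCCC(=O)OC)O[Li] | intermediate
26 | methyl (5Z,7S)-7-[(1R,2S)-4-bromo-2-(tert-butyldimethylsilyloxy)-2-[(Z)-oct-2-en-1-yl]-5-oxocyclopent-3-en-1-yl]-7-hydroxyhept-5-enoate | CCCCC/C=C\C[C@@]1(O[Si](C)(C)C(C)(C)C)C=C(Br)C(=O)[C@@H]1[C@H](/C=C\CCCC(=O)OC)O | intermediate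
27 | methyl (5Z,7S)-7-acetoxy-7-[(1R,2S)-4-bromo-2-(tert-butyldimethylsilyloxy)-2-[(Z)-oct-2-en-1-yl]-5-oxocyclopent-3-en-1-yl]hept-5-enoate | CCCCC/C=C\C[C@@]1(O[Si](C)(C)C(C)(C)C)C=C(Br)C(=O)[C@@H]1[C@H](/C=C\CCCC(=O)OC)OC(C)=O | intermediate
28 | methyl (5Z,7S)-7-acetoxy-7-[(1R,2S)-4-bromo-2-hydroxy-2-[(Z)-oct-2-en-1-yl]-5-oxocyclopent-3-en-1-yl]hept-5-enoate | CCCCC/C=C\C[C@@]1(O)C=C(Br)C(=O)[C@@H]1[C@H](/C=C\CCCC(=O)OC)OC(C)=O | target

Total step count: 15. Longest linear sequence: 10 steps (steps 1–6, 8, 13–15).

**Steps most likely to fail**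

Step 8.
- What may go wrong: the acylation at the surface of the polymeric acetylide may be sluggish. NBS may attack the C14=C15 alkene. Residues of the earlier stages may slow the gold catalyst. The silyl ether oxygen or the alkene may add to the gold-activated alkyne in place of the bromine shift.
- Fallback (stepwise, known chemistry, each intermediate purified): it sets out from 11 and returns at 16.
  - MeONHMe·HCl and pyridine convert 11 to the Weinreb amide (S,Z)-3-(tert-butyldimethylsilyloxy)-N-methoxy-N-methylundec-5-enamide F1.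
  - Lithium (trimethylsilyl)acetylide in THF at −78 °C gives 14, now isolated.
  - NBS with catalytic AgNO3 in acetone gives 15, now isolated.
  - The gold-catalysed cycloisomerisation of pure 15 with (BrettPhos)AuNTf2 in ClCH2CH2Cl then gives 16.

Step 13.
- What may go wrong: the bulky silyl group may shield the oxygen-bearing face, so facial selectivity at C8 erodes or reverses. The lithium chair may also give only modest anti selectivity.
- Fallback (directing group in place of a protecting group): it sets out from 16 and returns at 28.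
  - HF·pyridine frees (S)-2-bromo-4-hydroxy-4-[(Z)-oct-2-en-1-yl]cyclopent-2-en-1-one F2.
  - Bu2BOTf (2.2 equiv) and i-Pr2NEt give the O-borinate boron dienolate (S)-2-bromo-1,4-bis(dibutylboryloxy)-4-[(Z)-oct-2-en-1-yl]cyclopenta-1,3-diene... more simply the bis(dibutylboryl) dienolate of F2 F3. No free alkoxide is present, so no retro-aldol can occur. Its C12–O–B centre can bind 23 on the oxygen face, and the tight boron chair should raise the anti preference.
  - Hydrolytic work-up gives the diol methyl (5Z,7S)-7-[(1R,2S)-4-bromo-2-hydroxy-2-[(Z)-oct-2-en-1-yl]-5-oxocyclopent-3-en-1-yl]-7-hydroxyhept-5-enoate F4.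
  - Ac2O and pyridine at 0 °C acetylate only the secondary C7 hydroxyl, giving 28.

Step 12.
- What may go wrong: the Z-enal may drift to the E isomer during oxidation, handling or the aldol addition.
- Fallback (alkyne as a masked Z alkene): it sets out from 21 and returns at 27.
  - TEMPO/PhI(OAc)2 oxidation of 21 gives the geometrically inert ynal methyl 7-oxohept-5-ynoate F5.
  - Addition of dienolate 24 gives methyl (7R)-7-[(1R,2S)-4-bromo-2-(tert-butyldimethylsilyloxy)-2-[(Z)-oct-2-en-1-yl]-5-oxocyclopent-3-en-1-yl]-7-hydroxyhept-5-ynoate F6. The spatial arrangement is the same as in 26, and the descriptor changes only through the priorities.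
  - Acetylation gives methyl (7R)-7-acetoxy-7-[(1R,2S)-4-bromo-2-(tert-butyldimethylsilyloxy)-2-[(Z)-oct-2-en-1-yl]-5-oxocyclopent-3-en-1-yl]hept-5-ynoate F7.
  - Lindlar semi-hydrogenation, stopped after one equivalent of hydrogen, gives 27.

**Further compounds**
F1 | step 8 | (S,Z)-3-(tert-butyldimethylsilyloxy)-N-methoxy-N-methylundec-5-enamide | CCCCC/C=C\C[C@@H](CC(=O)N(C)OC)O[Si](C)(C)C(C)(C)C
F2 | step 13 | (S)-2-bromo-4-hydroxy-4-[(Z)-oct-2-en-1-yl]cyclopent-2-en-1-one | CCCCC/C=C\C[C@@]1(O)C=C(Br)C(=O)C1
F3 | step 13 | bis(dibutylboryl) dienolate of F2 | CCCCC/C=C\C[C@@]1(OB(CCCC)CCCC)C=C(Br)C(OB(CCCC)CCCC)=C1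
F4 | step 13 | methyl (5Z,7S)-7-[(1R,2S)-4-bromo-2-hydroxy-2-[(Z)-oct-2-en-1-yl]-5-oxocyclopent-3-en-1-yl]-7-hydroxyhept-5-enoate | CCCCC/C=C\C[C@@]1(O)C=C(Br)C(=O)[C@@H]1[C@H](/C=C\CCCC(=O)OC)O
F5 | step 12 | methyl 7-oxohept-5-ynoate | O=CC#CCCCC(=O)OC
F6 | step 12 | methyl (7R)-7-[(1R,2S)-4-bromo-2-(tert-butyldimethylsilyloxy)-2-[(Z)-oct-2-en-1-yl]-5-oxocyclopent-3-en-1-yl]-7-hydroxyhept-5-ynoate | CCCCC/C=C\C[C@@]1(O[Si](C)(C)C(C)(C)C)C=C(Br)C(=O)[C@@H]1[C@H](C#CCCCC(=O)OC)O
F7 | step 12 | methyl (7R)-7-acetoxy-7-[(1R,2S)-4-bromo-2-(tert-butyldimethylsilyloxy)-2-[(Z)-oct-2-en-1-yl]-5-oxocyclopent-3-en-1-yl]hept-5-ynoate | CCCCC/C=C\C[C@@]1(O[Si](C)(C)C(C)(C)C)C=C(Br)C(=O)[C@@H]1[C@H](C#CCCCC(=O)OC)OC(C)=O
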